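**Plan**

1. Retrosynthesis: ring C is opened in one stroke at O1–C8a and C2–C3, an aldol retron whose carbinol oxygen is also the ring oxygen. This gives a ring B aldehyde and a ring A methyl ketone with fluorine at C8a. The acetyl group is then cut at C4–C4a, and the C8 side chain at C1''–C2'' and at its C=C bond.
2. Enabling feature: C4 sits on C4a, ortho to C8a, and 1,3 to the C2–O1 carbinol. With C4 as an N-sulfinyl ketimine, an aza-enolate at C3 adds to the aldehyde, and the alkoxide formed lies six atoms from a C8a–F carbon activated by the ortho C4=N–S(O) group.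
3. Forward, ring A: 5-fluororesorcinol is protected and brominated at both carbons flanking fluorine. One bromine becomes the benzylic bromide that alkylates (R)-β-methyl-γ-butyrolactone; the other becomes the acetyl group once the chain is complete.
4. Forward, chain and ring C: lactone → lactol → one-carbon Wittig homologation → isopropylidene Wittig; then ketimine formation, closure of ring C (aldol addition/SNAr), and one acid step that frees ketone, phenols and alcohol.
5. Stereochemistry: C3'' comes from the lactone, C2'' from trans alkylation of its enolate, and C2 from the tert-butanesulfinyl group in the C–C bond formation. C2 is kept because the C2–O bond is never broken; fluorine fixes the chain at C8 rather than C6.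

Key step: step 13

Assumption 1: (R)-4-methyldihydrofuran-2(3H)-one is taken to be a catalogue compound.
Assumption 2: the sulfinyl group is taken to direct the aza-enolate addition (chair model, approach anti to tert-butyl). The enantiomer of 2-methylpropane-2-sulfinamide that gives the (S)-carbinol is used in step 11.

**Route**

Step 1
Reactants: 1 5-fluorobenzene-1,3-diol
Product: 2 1-fluoro-3,5-bis(methoxymethoxy)benzene
Conditions: MOMCl, i-Pr2NEt, CH2Cl2, 0 °C → rt
Reagents that add atoms: chloromethyl methyl ether, COCCl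
Why: Acetalisation of both phenols (MOM protection) gives ethers that survive organolithium reagents and fall off together under acid at the end.

Step 2
Reactants: 2 1-fluoro-3,5-bis(methoxymethoxy)benzene
Product: 3 1,3-dibromo-2-fluoro-4,6-bis(methoxymethoxy)benzene
Conditions: NBS (2 equiv), MeCN, 0 °C → rt
Reagents that add atoms: N-bromosuccinimide, O=C1CCC(=O)N1Br
Why: Electrophilic aromatic bromination should place each bromine para to one OMOM group and ortho to the other, that is at the two equivalent carbons flanking fluorine, the carbon between the two OMOM groups being the most shielded, as in the 4,6-dibromination of resorcinol diethers.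

Step 3
Reactants: 3 1,3-dibromo-2-fluoro-4,6-bis(methoxymethoxy)benzene
Product: 6 [3-bromo-2-fluoro-4,6-bis(methoxymethoxy)phenyl]methanol, via aryllithium 4 (not isolated), via aldehyde 5 (not isolated)
Conditions: n-BuLi (1 equiv), THF, −78 °C; DMF; then MeOH, NaBH4, −78 → 0 °C
Reagents that add atoms: N,N-dimethylformamide, CN(C)C=O
Why: Bromine–lithium exchange of one of two equivalent bromines (aryllithium 4 resists a second exchange and should be stable to loss of LiF at −78 °C) is followed by formylation with DMF and borohydride reduction of aldehyde 5 in the same flask.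

Step 4
Reactants: 6 [3-bromo-2-fluoro-4,6-bis(methoxymethoxy)phenyl]methanol
Product: 7 1-bromo-3-(bromomethyl)-2-fluoro-4,6-bis(methoxymethoxy)benzene
Conditions: CBr4, PPh3, CH2Cl2, 0 °C; used at once
Reagents that add atoms: carbon tetrabromide, BrC(Br)(Br)Br
Why: The Appel reaction runs under neutral conditions that leave the MOM acetals intact, and the labile electron-rich benzylic bromide is carried on without storage.

Step 5
Reactants: 8 (R)-4-methyldihydrofuran-2(3H)-one; 7 1-bromo-3-(bromomethyl)-2-fluoro-4,6-bis(methoxymethoxy)benzene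
Product: 10 (3R,4R)-3-[3-bromo-2-fluoro-4,6-bis(methoxymethoxy)benzyl]-4-methyldihydrofuran-2(3H)-one, via lithium enolate 9 (not isolated)
Conditions: LDA, THF, −78 °C; then 7, DMPU, −78 → −40 °C
Reagents that add atoms: none
Why: In this alkylation of the lithium enolate of a β-substituted γ-butyrolactone the benzylic bromide should approach the face anti to the C4 methyl group, giving the trans-3,4-disubstituted lactone and so setting C2'' (R) from the stereocenter of the starting lactone.

Step 6
Reactants: 10 (3R,4R)-3-[3-bromo-2-fluoro-4,6-bis(methoxymethoxy)benzyl]-4-methyldihydrofuran-2(3H)-one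
Product: 11 (3R,4R)-3-[3-bromo-2-fluoro-4,6-bis(methoxymethoxy)benzyl]-4-methyltetrahydrofuran-2-ol (anomers)
Conditions: DIBAL-H, CH2Cl2, −78 °C; Rochelle salt work-up
Reagents that add atoms: none
Why: Partial reduction of a lactone with DIBAL-H stops at the aluminium hemiacetal at −78 °C and gives the lactol on work-up, the aryl bromide and fluoride being inert.

Step 7
Reactants: 11 (3R,4R)-3-[3-bromo-2-fluoro-4,6-bis(methoxymethoxy)benzyl]-4-methyltetrahydrofuran-2-ol
Product: 13 (4S,5R)-4-[3-bromo-2-fluoro-4,6-bis(methoxymethoxy)benzyl]-5-methyltetrahydro-2H-pyran-2-ol (anomers), via enol ether 12 (not isolated)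
Conditions: [Ph3PCH2OMe]Cl, KHMDS, THF, 0 °C → rt; then 1 M HCl, THF, 0 °C → rt (brief)
Reagents that add atoms: (methoxymethyl)triphenylphosphonium chloride, COC[P+](c1ccccc1)(c1ccccc1)c1ccccc1.[Cl-]; water, O
Why: Wittig methoxymethylenation of the lactol through its hydroxy aldehyde form and hydrolysis of enol ether 12 amount to a one-carbon homologation, the new aldehyde closing on the primary alcohol as a six-membered lactol in which C2'' is β to the carbonyl and can no longer epimerise, while brief cold dilute acid should leave the aryl MOM ethers in place.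

Step 8
Reactants: 13 (4S,5R)-4-[3-bromo-2-fluoro-4,6-bis(methoxymethoxy)benzyl]-5-methyltetrahydro-2H-pyran-2-ol
Product: 14 (2R,3R)-3-[3-bromo-2-fluoro-4,6-bis(methoxymethoxy)benzyl]-2,6-dimethylhept-5-en-1-ol
Conditions: [i-PrPPh3]I, n-BuLi, THF, 0 °C (ylide preformed); then 13, 0 °C → rt
Reagents that add atoms: isopropyltriphenylphosphonium iodide, CC(C)[P+](c1ccccc1)(c1ccccc1)c1ccccc1.[I-]
Why: Wittig olefination of the lactol with the unstabilised isopropylidene ylide forms the trisubstituted alkene of the prenyl unit and frees the primary alcohol, the ylide being preformed so that no butyllithium meets the aryl bromide.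

Step 9
Reactants: 14 (2R,3R)-3-[3-bromo-2-fluoro-4,6-bis(methoxymethoxy)benzyl]-2,6-dimethylhept-5-en-1-ol
Product: 15 {[(2R,3R)-3-[3-bromo-2-fluoro-4,6-bis(methoxymethoxy)benzyl]-2,6-dimethylhept-5-en-1-yl]oxy}(tert-butyl)dimethylsilane
Conditions: TBSCl, imidazole, DMF, rt
Reagents that add atoms: tert-butyldimethylsilyl chloride, CC(C)(C)[Si](C)(C)Cl
Why: Silylation of the primary alcohol ensures that no alkoxide competes in the organolithium step or in the later ring closure, where it could attack C8a in a seven-membered mode.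

Step 10
Reactants: 15 {[(2R,3R)-3-[3-bromo-2-fluoro-4,6-bis(methoxymethoxy)benzyl]-2,6-dimethylhept-5-en-1-yl]oxy}(tert-butyl)dimethylsilane
Product: 17 1-{3-[(2R,3R)-4-(tert-butyldimethylsilyloxy)-3-methyl-2-(3-methylbut-2-en-1-yl)butyl]-2-fluoro-4,6-bis(methoxymethoxy)phenyl}ethan-1-one, via aryllithium 16 (not isolated)
Conditions: n-BuLi, THF, −78 °C; MeC(O)N(OMe)Me, −78 → −40 °C
Reagents that add atoms: N-methoxy-N-methylacetamide, CC(=O)N(C)OC
Why: Bromine–lithium exchange at −78 °C gives aryllithium 16, which is acylated by the Weinreb amide through a chelated tetrahedral adduct that prevents over-addition.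

Step 11
Reactants: 17 1-{3-[(2R,3R)-4-(tert-butyldimethylsilyloxy)-3-methyl-2-(3-methylbut-2-en-1-yl)butyl]-2-fluoro-4,6-bis(methoxymethoxy)phenyl}ethan-1-one; 18 2-methylpropane-2-sulfinamide (the enantiomer that gives the (S)-carbinol in step 13)
Product: 19 (E)-N-(1-{3-[(2R,3R)-4-(tert-butyldimethylsilyloxy)-3-methyl-2-(3-methylbut-2-en-1-yl)butyl]-2-fluoro-4,6-bis(methoxymethoxy)phenyl}ethylidene)-2-methylpropane-2-sulfinamide
Conditions: Ti(OEt)4, THF, 70 °C
Reagents that add atoms: none
Why: Condensation of a ketone with tert-butanesulfinamide promoted by Ti(OEt)4 as Lewis acid and water scavenger is a standard ketimine synthesis, fluorine is small enough for the doubly ortho-substituted ketone to react on heating, and the E isomer (sulfinyl group anti to the aryl ring) is expected.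

Step 12
Reactants: 20 4-hydroxy-2-methoxybenzaldehyde
Product: 21 2-methoxy-4-(methoxymethoxy)benzaldehyde
Conditions: MOMCl, i-Pr2NEt, CH2Cl2, 0 °C → rt
Reagents that add atoms: chloromethyl methyl ether, COCCl
Why: MOM protection of the phenol is chosen so that all phenols are unmasked together by acid at the end.

Step 13
Reactants: 19 (E)-N-(1-{3-[(2R,3R)-4-(tert-butyldimethylsilyloxy)-3-methyl-2-(3-methylbut-2-en-1-yl)butyl]-2-fluoro-4,6-bis(methoxymethoxy)phenyl}ethylidene)-2-methylpropane-2-sulfinamide; 21 2-methoxy-4-(methoxymethoxy)benzaldehyde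
Product: 24 N-{(2S,4E)-8-[(2R,3R)-4-(tert-butyldimethylsilyloxy)-3-methyl-2-(3-methylbut-2-en-1-yl)butyl]-2-[2-methoxy-4-(methoxymethoxy)phenyl]-5,7-bis(methoxymethoxy)chroman-4-ylidene}-2-methylpropane-2-sulfinamide, via magnesium aza-enolate 22 (not isolated), via magnesium aldolate 23 (not isolated)
Conditions: LDA, THF, −78 °C; MgBr2·OEt2; 21, −78 °C; then DMPU, −78 → 40 °C
Reagents that add atoms: none
Why: Proposed new method: LDA removes a proton from the C3 methyl group of 19, the magnesium aza-enolate 22 adds to aldehyde 21 to give aldolate 23 (C2–C3 bond), and on warming the alkoxide oxygen attacks C8a of ring A, which carries fluorine ortho to the C4=N–S(O) acceptor, and fluoride leaves from the Meisenheimer adduct (O1–C8a bond). The closest known reaction types are the aldol-type addition of metalloenamines of N-tert-butanesulfinyl methyl ketimines to aldehydes and the intramolecular SNAr of alkoxides on ortho-fluoroaryl ketones or their masked forms that gives chroman-4-ones; they have not been joined in one flask, nor has the sulfinyl ketimine served as the activating group for the displacement. Ring C closes in a six-membered mode by attack on the trigonal carbon C8a (6-endo-trig counted through the C8a=C4a–C4=N acceptor, which takes up the charge; 6-exo-trig counted through the C8a=C8 bond). C2 is the only new stereocenter and is set in the carbon–carbon bond formation by the sulfur stereocenter through a chair-like magnesium-bridged transition state with the aldehyde aryl group equatorial and approach anti to the tert-butyl group; the C2–O bond is not broken in the ring closure, so the configuration passes into 24 with retention. The step needs ring closure to outrun retro-addition and β-elimination, which is secured by keeping C4 as the imine (a poorer leaving enolate and a less acidic C3 than in a ketone aldolate) and by magnesium, which holds the aldolate and assists the loss of fluoride; it also needs oxygen to bond to C8a and not to C5, which is secured by fluorine being the only leaving group on ring A, so the chain ends up at C8. Any C2 epimer is a diastereomer of 24 and is removed by chromatography.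

Step 14
Reactants: 24 N-{(2S,4E)-8-[(2R,3R)-4-(tert-butyldimethylsilyloxy)-3-methyl-2-(3-methylbut-2-en-1-yl)butyl]-2-[2-methoxy-4-(methoxymethoxy)phenyl]-5,7-bis(methoxymethoxy)chroman-4-ylidene}-2-methylpropane-2-sulfinamide
Product: 25 (2S)-5,7-dihydroxy-2-(4-hydroxy-2-methoxyphenyl)-8-[(2R,3R)-4-hydroxy-3-methyl-2-(3-methylbut-2-en-1-yl)butyl]chroman-4-one
Conditions: 2 M HCl (aq), THF, 0 °C → rt; then MeOH, 40 °C
Reagents that add atoms: water, O
Why: Aqueous acid hydrolyses the N-sulfinyl ketimine at C4 to the ketone (water adds to C4 and the sulfinamide leaves) and acid methanolysis in the same flask cleaves the three aryl MOM acetals and the silyl ether, low temperature and short time being used to spare C2 and the trisubstituted alkene.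

**Compound list**

1 | 5-fluorobenzene-1,3-diol | Oc1cc(O)cc(F)c1 | starting material
2 | 1-fluoro-3,5-bis(methoxymethoxy)benzene | COCOc1cc(F)cc(OCOC)c1 | intermediate
3 | 1,3-dibromo-2-fluoro-4,6-bis(methoxymethoxy)benzene | COCOc1cc(OCOC)c(Br)c(F)c1Br | intermediate
4 | [3-bromo-2-fluoro-4,6-bis(methoxymethoxy)phenyl]lithium | COCOc1cc(OCOC)c(Br)c(F)c1[Li] | intermediate (not isolated)
5 | 3-bromo-2-fluoro-4,6-bis(methoxymethoxy)benzaldehyde | COCOc1cc(OCOC)c(Br)c(F)c1C=O | intermediate (not isolated)
6 | [3-bromo-2-fluoro-4,6-bis(methoxymethoxy)phenyl]methanol | COCOc1cc(OCOC)c(Br)c(F)c1CO | intermediate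
7 | 1-bromo-3-(bromomethyl)-2-fluoro-4,6-bis(methoxymethoxy)benzene | COCOc1cc(OCOC)c(Br)c(F)c1CBr | intermediate
8 | (R)-4-methyldihydrofuran-2(3H)-one | O=C1C[C@@H](C)CO1 | starting material
9 | lithium enolate of 8, lithium (R)-3-methyl-2,3-dihydrofuran-5-olate | [Li]OC1=C[C@@H](C)CO1 | intermediate (not isolated)
10 | (3R,4R)-3-[3-bromo-2-fluoro-4,6-bis(methoxymethoxy)benzyl]-4-methyldihydrofuran-2(3H)-one (trans) | COCOc1cc(OCOC)c(Br)c(F)c1C[C@H]1C(=O)OC[C@@H]1C | intermediate
11 | (3R,4R)-3-[3-bromo-2-fluoro-4,6-bis(methoxymethoxy)benzyl]-4-methyltetrahydrofuran-2-ol (anomers) | COCOc1cc(OCOC)c(Br)c(F)c1C[C@H]1C(O)OC[C@@H]1C | intermediate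
12 | (2R,3R)-3-[3-bromo-2-fluoro-4,6-bis(methoxymethoxy)benzyl]-5-methoxy-2-methylpent-4-en-1-ol (E/Z mixture) | COCOc1cc(OCOC)c(Br)c(F)c1C[C@@H](C=COC)[C@@H](C)CO | intermediate (not isolated)
13 | (4S,5R)-4-[3-bromo-2-fluoro-4,6-bis(methoxymethoxy)benzyl]-5-methyltetrahydro-2H-pyran-2-ol (4,5-trans, anomers) | COCOc1cc(OCOC)c(Br)c(F)c1C[C@H]1CC(O)OC[C@@H]1C | intermediate
14 | (2R,3R)-3-[3-bromo-2-fluoro-4,6-bis(methoxymethoxy)benzyl]-2,6-dimethylhept-5-en-1-ol | COCOc1cc(OCOC)c(Br)c(F)c1C[C@@H](CC=C(C)C)[C@@H](C)CO | intermediate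
15 | {[(2R,3R)-3-[3-bromo-2-fluoro-4,6-bis(methoxymethoxy)benzyl]-2,6-dimethylhept-5-en-1-yl]oxy}(tert-butyl)dimethylsilane | COCOc1cc(OCOC)c(Br)c(F)c1C[C@@H](CC=C(C)C)[C@@H](C)CO[Si](C)(C)C(C)(C)C | intermediate
16 | aryllithium from 15 (lithium in place of bromine) | COCOc1cc(OCOC)c([Li])c(F)c1C[C@@H](CC=C(C)C)[C@@H](C)CO[Si](C)(C)C(C)(C)C | intermediate (not isolated)
17 | 1-{3-[(2R,3R)-4-(tert-butyldimethylsilyloxy)-3-methyl-2-(3-methylbut-2-en-1-yl)butyl]-2-fluoro-4,6-bis(methoxymethoxy)phenyl}ethan-1-one | CC(=O)c1c(F)c(C[C@@H](CC=C(C)C)[C@@H](C)CO[Si](C)(C)C(C)(C)C)c(OCOC)cc1OCOC | intermediate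
18 | 2-methylpropane-2-sulfinamide (one enantiomer; the structures of 18, 19 and 22–24 do not show its hand) | CC(C)(C)S(=O)N | starting material
19 | (E)-N-(1-{3-[(2R,3R)-4-(tert-butyldimethylsilyloxy)-3-methyl-2-(3-methylbut-2-en-1-yl)butyl]-2-fluoro-4,6-bis(methoxymethoxy)phenyl}ethylidene)-2-methylpropane-2-sulfinamide | C/C(=N\S(=O)C(C)(C)C)c1c(F)c(C[C@@H](CC=C(C)C)[C@@H](C)CO[Si](C)(C)C(C)(C)C)c(OCOC)cc1OCOC | intermediate
20 | 4-hydroxy-2-methoxybenzaldehyde | COc1cc(O)ccc1C=O | starting material
21 | 2-methoxy-4-(methoxymethoxy)benzaldehyde | COCOc1ccc(C=O)c(OC)c1 | intermediate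
22 | bromomagnesium aza-enolate of 19 (N-metalated N-sulfinyl enamide) | C=C(N([Mg]Br)S(=O)C(C)(C)C)c1c(F)c(C[C@@H](CC=C(C)C)[C@@H](C)CO[Si](C)(C)C(C)(C)C)c(OCOC)cc1OCOC | intermediate (not isolated)
23 | bromomagnesium alkoxide of N-{(1E,3S)-1-[ring A aryl of 19]-3-hydroxy-3-[2-methoxy-4-(methoxymethoxy)phenyl]propylidene}-2-methylpropane-2-sulfinamide | COc1cc(OCOC)ccc1[C@@H](O[Mg]Br)C/C(=N\S(=O)C(C)(C)C)c1c(F)c(C[C@@H](CC=C(C)C)[C@@H](C)CO[Si](C)(C)C(C)(C)C)c(OCOC)cc1OCOC | intermediate (not isolated)
24 | N-{(2S,4E)-8-[(2R,3R)-4-(tert-butyldimethylsilyloxy)-3-methyl-2-(3-methylbut-2-en-1-yl)butyl]-2-[2-methoxy-4-(methoxymethoxy)phenyl]-5,7-bis(methoxymethoxy)chroman-4-ylidene}-2-methylpropane-2-sulfinamide | COc1cc(OCOC)ccc1[C@@H]1C/C(=N\S(=O)C(C)(C)C)c2c(OCOC)cc(OCOC)c(C[C@@H](CC=C(C)C)[C@@H](C)CO[Si](C)(C)C(C)(C)C)c2O1 | intermediate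
25 | (2S)-5,7-dihydroxy-2-(4-hydroxy-2-methoxyphenyl)-8-[(2R,3R)-4-hydroxy-3-methyl-2-(3-methylbut-2-en-1-yl)butyl]chroman-4-one | COc1cc(O)ccc1[C@@H]1CC(=O)c2c(O)cc(O)c(C[C@@H](CC=C(C)C)[C@@H](C)CO)c2O1 | target

**Summary**

Total step count: 14. Longest linear sequence: 13 steps (steps 1 to 11, then 13 and 14); step 12 is the one-step side branch.

Steps most likely to fail:

1. Step 13 (bears the label "Proposed new method:"). The aldolate may revert to aza-enolate and aldehyde on warming before the ring closes, which would erode control at C2. The magnesium alkoxide may attack the fluoroarene too slowly, and sulfinyl transfer from nitrogen to oxygen or β-elimination may compete. The fallback uses known chemistry, a chalcone route in which the ring oxygen is placed on ring A first; it sets out from ketone 17 and returns at 25. Ketone 17 is treated with 2-(methylsulfonyl)ethanol and NaH in DMF, which displaces fluoride to give the 2-(methylsulfonyl)ethyl aryl ether F1. This loses methyl vinyl sulfone in the same flask to give the 2-hydroxyacetophenone F2. Claisen–Schmidt condensation of F2 with aldehyde 21 (KOH, EtOH) gives the 2'-hydroxychalcone F3. Its only free phenol is the one at the future C8a, so oxa-Michael closure (NaOAc, EtOH, reflux) can only give the 8-substituted flavanone, as the protected (2S)-flavanone F4 and its (2R) epimer F5. These are diastereomers because of the side-chain stereocenters and would be separated by preparative HPLC, F5 being put back through the same equilibration. Acid unmasking of F4 as in step 14 gives 25.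

2. Step 14. Acid may ionise the C2–O1 bond, because the C2 cation is stabilised by the 2'-methoxy and 4'-oxygen groups of ring B, and this would epimerise C2. The alkene may be hydrated. If the S–N bond is cleaved before the C=N bond, the N–H ketiminium, stabilised by the three oxygens of ring A, may hydrolyse slowly. The fallback sets out from 24 and returns at 25. AcOH–THF–H2O at rt hydrolyses the sulfinyl ketimine and removes the silyl ether without touching the aryl MOM ethers, to give the tris-MOM flavanone F6. The MOM groups are then removed under non-protic conditions with TMSOTf and 2,2'-bipyridyl in CH2Cl2 at 0 °C, followed by water.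

3. Step 5. The electron-rich benzylic bromide 7 may ionise and self-alkylate before it meets the enolate, and dialkylation may occur. The fallback avoids the bromide; it sets out from aldehyde 5 (isolated by leaving out the borohydride in step 3) and lactone 8 and returns at 10. Aldol addition of enolate 9 to 5 gives the β-hydroxy lactone F7. Its mesylate F8 (MsCl, Et3N, not isolated) is eliminated with DBU to the (E)-α-arylidene lactone F9. Conjugate reduction with LiBH(s-Bu)3, which leaves the aryl bromide untouched, and protonation give 10 together with its cis epimer F10. DBU then equilibrates the mixture toward the more stable trans lactone 10.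

**Further compounds**

F1 | step 13 | 1-{3-[(2R,3R)-4-(tert-butyldimethylsilyloxy)-3-methyl-2-(3-methylbut-2-en-1-yl)butyl]-4,6-bis(methoxymethoxy)-2-[2-(methylsulfonyl)ethoxy]phenyl}ethan-1-one (not isolated) | CC(=O)c1c(OCCS(C)(=O)=O)c(C[C@@H](CC=C(C)C)[C@@H](C)CO[Si](C)(C)C(C)(C)C)c(OCOC)cc1OCOC
F2 | step 13 | 1-{3-[(2R,3R)-4-(tert-butyldimethylsilyloxy)-3-methyl-2-(3-methylbut-2-en-1-yl)butyl]-2-hydroxy-4,6-bis(methoxymethoxy)phenyl}ethan-1-one | CC(=O)c1c(O)c(C[C@@H](CC=C(C)C)[C@@H](C)CO[Si](C)(C)C(C)(C)C)c(OCOC)cc1OCOC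
F3 | step 13 | (E)-1-{3-[(2R,3R)-4-(tert-butyldimethylsilyloxy)-3-methyl-2-(3-methylbut-2-en-1-yl)butyl]-2-hydroxy-4,6-bis(methoxymethoxy)phenyl}-3-[2-methoxy-4-(methoxymethoxy)phenyl]prop-2-en-1-one | COc1cc(OCOC)ccc1/C=C/C(=O)c1c(O)c(C[C@@H](CC=C(C)C)[C@@H](C)CO[Si](C)(C)C(C)(C)C)c(OCOC)cc1OCOC
F4 | step 13 | (2S)-8-[(2R,3R)-4-(tert-butyldimethylsilyloxy)-3-methyl-2-(3-methylbut-2-en-1-yl)butyl]-2-[2-methoxy-4-(methoxymethoxy)phenyl]-5,7-bis(methoxymethoxy)chroman-4-one | COc1cc(OCOC)ccc1[C@@H]1CC(=O)c2c(OCOC)cc(OCOC)c(C[C@@H](CC=C(C)C)[C@@H](C)CO[Si](C)(C)C(C)(C)C)c2O1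
F5 | step 13 | (2R) epimer of F4 | COc1cc(OCOC)ccc1[C@H]1CC(=O)c2c(OCOC)cc(OCOC)c(C[C@@H](CC=C(C)C)[C@@H](C)CO[Si](C)(C)C(C)(C)C)c2O1
F6 | step 14 | (2S)-8-[(2R,3R)-4-hydroxy-3-methyl-2-(3-methylbut-2-en-1-yl)butyl]-2-[2-methoxy-4-(methoxymethoxy)phenyl]-5,7-bis(methoxymethoxy)chroman-4-one | COc1cc(OCOC)ccc1[C@@H]1CC(=O)c2c(OCOC)cc(OCOC)c(C[C@@H](CC=C(C)C)[C@@H](C)CO)c2O1
F7 | step 5 | (3S,4R)-3-{[3-bromo-2-fluoro-4,6-bis(methoxymethoxy)phenyl](hydroxy)methyl}-4-methyldihydrofuran-2(3H)-one (3,4-trans, carbinol epimers) | COCOc1cc(OCOC)c(Br)c(F)c1C(O)[C@H]1C(=O)OC[C@@H]1C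
F8 | step 5 | methanesulfonate of F7 (not isolated) | COCOc1cc(OCOC)c(Br)c(F)c1C(OS(C)(=O)=O)[C@H]1C(=O)OC[C@@H]1C
F9 | step 5 | (R,E)-3-[3-bromo-2-fluoro-4,6-bis(methoxymethoxy)benzylidene]-4-methyldihydrofuran-2(3H)-one | COCOc1cc(OCOC)c(Br)c(F)c1/C=C1/C(=O)OC[C@@H]1C
F10 | step 5 | (3S,4R)-3-[3-bromo-2-fluoro-4,6-bis(methoxymethoxy)benzyl]-4-methyldihydrofuran-2(3H)-one (cis epimer of 10) | COCOc1cc(OCOC)c(Br)c(F)c1C[C@@H]1C(=O)OC[C@@H]1C
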